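The winter and dawn runs were what I had for a flask in which starting material, under a held gas phase, turns into product.

| flask | starting material | gas phase | remark | time |
|---|---|---|---|---|
| winter | 0.50 M | 36 mM (held) | run made earlier |  |
| dawn | 0.75 M | 36 mM (held) | run made earlier |  |
| flask | 1.0 M | 36 mM (held) |  | 40 min |

| run | time / min | product / % |
|---|---|---|
| winter | 1.50 | 6.2 |
| winter | 5.00 | 19.8 |
| winter | 10.0 | 40.5 |
| winter | 15.0 | 60.1 |
| winter | 20.0 | 73.8 |
| winter | 25.0 | 84.4 |
| winter | 30.0 | 92.3 |
| dawn | 2.50 | 6.2 |
| dawn | 4.00 | 12.7 |
| dawn | 6.00 | 20.3 |
| dawn | 10.0 | 33.9 |
| dawn | 15.0 | 47.9 |
| dawn | 20.0 | 61.7 |
| dawn | 30.0 | 83.7 |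

(readings scatter by 1 percentage point)

- which holds at 40 min: what has brought the reaction to rest, or that it has not come to rest (it is still moving / forward and back rates have come level / all of the starting material has reacted)
- the product standing at 40 min, as a percentage of the starting material charged

- the analysis behind the earlier runs scatters by 1 percentage point, standard deviation
- at the start none of the gas phase is in solution
- the reaction counts as stopped when no species that holds the starting material changes by six tenths of a point or more over the second half of the time

I put the readings into molar terms and asked whether a poorer run is simply a later stretch of a richer one, which is the time-shifted overlay. The dawn run made product at 0.0254 M min⁻¹ over its first 10.0 min. At that pace the dawn run took a time I call the head start, the time to come down from its own charge to the winter charge: 9.83 min. As a test, the winter run held 0.131 M of starting material at 20.0 min, and the dawn run held 0.122 M at 30.0 min, about one head start later.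

The flask's step down to the dawn charge is the same size, so I assumed the same head start, though no run shows the pace above that charge. The flask at 39.8 min should then match the last dawn reading, giving 87.8% product. The dawn run gained 22 percentage points over its last 10.0 min, so I expected the flask to be still moving.

The forecast, made by another road, gave 90% and "it is still moving", noting that “a saturating rate law gives a similar result”. The flask gave 88.5% and "it is still moving".

    starting material + dissolved gas → product (k = 0.0790 M⁻¹ s⁻¹)
    gas phase ⇌ dissolved gas, rate k2*(csat - [dissolved gas]) (kL = 0.0160 s⁻¹)
    dissolved gas ⇌ dormant form (K = 6.70, k = 0.00170 s⁻¹)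

In the flask, gas passed into solution while starting material consumed it: at 20.0 min, starting material stood at 48.1%, dissolved gas at 0.0103 M and dormant form at 0.0138 M. By 40.0 min, starting material was down to 11.5%, while dissolved gas had risen to 0.0214 M and dormant form to 0.0373 M. The head start had placed 0.122 M of starting material in the flask at 39.8 min, and the flask held 0.115 M at 40.0 min. Moved by 9.83 min, the dawn reading at 15.0 min gave 60.9% product for this flask at 24.8 min, and the same flask read at 25 min stood at 63.1%.

All runs are calculated on assumed constants; the scatter is artificial.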